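Slowness, the minutes that 0.074 M of target would take at a run's pace, is read here as a sum of parts: one for the catalyst's own steps, one that grows as starting material thins, and one that grows as second substrate thins. The apparent order in second substrate is then the last part's share of the slowness, multiplied by charge over what remains. Zero on this scale is a saturated catalyst.

all flasks: free enzyme 0.51 µM; impurity 0.092 µM

|  | starting material | second substrate | scavenger | remark |
|---|---|---|---|---|
| delta | 0.074 M | 0.056 M | 0.037 M | run made earlier |
| alpha | 0.074 M | 0.22 M | 0.037 M | run made earlier |
| gamma | 0.15 M | 0.111 M | 0.037 M | run made earlier |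
| flask | 0.074 M | 0.111 M | 0.0370 M |  |

- delta (time / min: target / %): 0.200: 23.1; 0.667: 61.0; 1.00: 73.7; 1.50: 76.1; 2.50: 77.6; 3.00: 75.3
- alpha (time / min: target / %): 0.500: 65.3; 1.00: 96.3; 1.50: 99.9; 2.00: 99.7; 2.50: 99.2; 3.00: 100.3
- gamma (time / min: target / %): 0.250: 18.1; 0.833: 54.6; 1.33: 71.1; 2.00: 72.5; 3.00: 74.6

(standard deviation of a reading: 1 percentage point)

- amounts and yields of first product count idle adduct too
- steps under discussion: starting material + free enzyme <-> first complex; first complex -> loaded enzyme + first product; second substrate + loaded enzyme <-> second complex; second complex -> free enzyme + target; free enzyme + impurity -> spent catalyst; second substrate + first product <-> idle adduct; scavenger + first product -> scavenged by-product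

- apparent order in second substrate when 10 % of the starting material are converted (percent change of the rate of making target for one percent more second substrate charged)

Second substrate is the first setting. By hand, more of it shrinks its own part and leaves the others. The delta plateau near 77.6 % matches the charge ratio of 75.7 %, so second substrate goes one for one with target. The delta run reaches 61.0 % in 0.667 min, a slowness of 1.09 min, and the alpha run reaches 65.3 % in 0.500 min, a slowness of 0.766 min. The average inverse of second substrate differs between them by 31.2 M⁻¹, so at 0.104 M, what one-for-one use leaves in the flask at 10 % conversion, its part is 0.101 min.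

Starting material is the next setting. By hand, more of it shrinks its part, and the gamma run at 0.15 M shows a slowness of 0.753 min up to 0.833 min, close to alpha's 0.766 min, although gamma holds 0.111 M of second substrate against alpha's 0.22 M, so two settings differ there.

For the flask, with alpha's slowness as the whole, the second-substrate share of slowness is 13.2 %, which gives an order of 0.142. This reckoning of my own lies above the forecast, which gives 0.11, within 0.04 to 0.25: “The enzyme is near saturation”.

The flask gives 0.13.

    starting material + free enzyme ⇌ first complex (K = 24.0 M⁻¹, k = 1.60 × 10⁶ M⁻¹ s⁻¹)
    first complex → loaded enzyme + first product (k = 16000 s⁻¹)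
    second substrate + loaded enzyme ⇌ second complex (K = 140 M⁻¹, k = 4.60 × 10⁵ M⁻¹ s⁻¹)
    second complex → free enzyme + target (k = 9000 s⁻¹)
    free enzyme + impurity → spent catalyst (k = 7.30 × 10⁷ M⁻¹ s⁻¹)
    second substrate + first product ⇌ idle adduct, settled at all times (K = 4.40 M⁻¹)
    scavenger + first product → scavenged by-product (k = 1.50 M⁻¹ s⁻¹)

Read back through the same rule, the flask's order means a share of 11.7 %, a little under the 13.2 % reckoned. Part of the flask's slowness is lost catalyst: without the step from free enzyme and impurity to spent catalyst, the rate at 10 % conversion is 1.22 times the actual one, and the apparent order in free enzyme goes from 1.2 to 1.0. Carried to the delta run at 10 % conversion, the share gives a slowness of 0.880 min, and the delta reading up to 0.200 min shows 0.866 min.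

The earlier runs and the new flask were computed for substances that don't exist; the scatter is artificial.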